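**Plan**

- Numbering: dioxane ring O1–C2(aryl)–C3(CH2OH)–O4, with O1 para to the acrylate on ring A. Retrosynthesis first returns the acid and the guaiacyl phenol to a methyl ester and a pivalate and the C3 CH2OH to a formyl group, then cuts C2–C3 and O1–C2 together.
- Enabling feature: C2 lies between O1 and C3 like the carbonyl carbon of an aromatic aldehyde after addition, and C3 is the alpha carbon of an acetaldehyde unit carried on O4. The two pieces are therefore vanillin pivalate and a (2-hydroxyaryloxy)acetaldehyde.
- Forward: ring A is prepared first (O4–CH2 bond by phenol alkylation, acrylate by Wittig reaction, unmasking to the hydroxy aldehyde). The two arenes are then joined and the dioxane ring, the only ring made, closes in the same amine-catalysed step. Reduction and hydrolysis finish.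
- Stereochemistry: C2 comes from the chiral primary amine salt (face-selective phenol addition to the iminium ion). C3 follows by equilibration of the enolisable aldehyde to trans. The E alkene comes from the stabilised ylide.

Key step: step 6

Assumption: the quinine-derived amine is taken to deliver the 2R centre by analogy with its oxa-Michael ring closures; if the opposite sense is found, the pseudo-enantiomeric quinidine-derived amine is used with no other change.

**Route**

Step 1
Reactants: 1 3,4-dihydroxybenzaldehyde
Product: 2 3-hydroxy-4-(methoxymethoxy)benzaldehyde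
Conditions: MOMCl (1.05 equiv), K2CO3 (1.1 equiv), acetone, 0 °C to rt
Reagents that add atoms: chloromethyl methyl ether (MOMCl), COCCl
Why: Williamson-type O-alkylation; the 4-OH para to the formyl group is the more acidic phenol, so one equivalent of carbonate should give mainly its phenoxide and place the MOM group there, a known regioselective monoprotection of this catechol.

Step 2
Reactants: 2 3-hydroxy-4-(methoxymethoxy)benzaldehyde; 3 bromoacetaldehyde diethyl acetal
Product: 4 3-(2,2-diethoxyethoxy)-4-(methoxymethoxy)benzaldehyde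
Conditions: K2CO3, KI (cat.), DMF, 100 °C
Reagents that add atoms: none
Why: Williamson ether synthesis on the remaining phenol; the beta,beta-dialkoxy bromide is a slow SN2 partner, hence iodide catalysis and heat, which the MOM ether and the aryl aldehyde tolerate.

Step 3
Reactants: 4 3-(2,2-diethoxyethoxy)-4-(methoxymethoxy)benzaldehyde; 5 methyl (triphenylphosphoranylidene)acetate
Product: 6 methyl (E)-3-[3-(2,2-diethoxyethoxy)-4-(methoxymethoxy)phenyl]prop-2-enoate
Conditions: toluene, 80 °C
Reagents that add atoms: none
Why: Wittig olefination with a stabilised ylide, which should give the E-cinnamate; the acetal and the MOM ether are inert.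

Step 4
Reactants: 6 methyl (E)-3-[3-(2,2-diethoxyethoxy)-4-(methoxymethoxy)phenyl]prop-2-enoate
Product: 8 methyl (E)-3-[4-hydroxy-3-(2-oxoethoxy)phenyl]prop-2-enoate (hydroxy aldehyde; expected mainly as its lactol), via MOM-protected aldehyde 7 (not isolated)
Conditions: 3 M aq. HCl, THF, 45 °C
Reagents that add atoms: water, O
Why: Acid-catalysed acetal hydrolysis; the diethyl acetal should open first and the aryl MOM ether follow, and the freed phenol captures the aldehyde as a six-membered lactol, the known resting form of 2-(2-hydroxyphenoxy)acetaldehydes, which shields it from self-condensation while the methyl ester survives dilute acid.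

Step 5
Reactants: 9 vanillin
Product: 10 4-formyl-2-methoxyphenyl 2,2-dimethylpropanoate (vanillin pivalate)
Conditions: PivCl, Et3N, DMAP (cat.), CH2Cl2, 0 °C to rt
Reagents that add atoms: pivaloyl chloride, CC(C)(C)C(Cl)=O
Why: DMAP-catalysed acylation of a phenol; vanillin esters are activated aryl esters, and the hindered pivalate should resist aminolysis by the primary amine and acyl transfer to the ring A phenol in step 6 while keeping the guaiacyl ring electron-poor.

Step 6
Reactants: 8 methyl (E)-3-[4-hydroxy-3-(2-oxoethoxy)phenyl]prop-2-enoate; 10 4-formyl-2-methoxyphenyl 2,2-dimethylpropanoate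
Product: 12 methyl (E)-3-{(2R,3S)-3-formyl-2-[3-methoxy-4-(pivaloyloxy)phenyl]-2,3-dihydro-1,4-benzodioxin-6-yl}prop-2-enoate, via alpha-aryloxy enal 11 (not isolated)
Conditions: 9-amino-9-deoxy-epi-quinine (20 mol%), CF3CO2H (40 mol%), 10 (1.5 equiv), CHCl3, 35 °C; cold aq. citric acid wash, crude product used at once
Reagents that add atoms: none
Why: Proposed new method: the amine salt turns the open form of 8 into an alpha-aryloxy enamine, which condenses with the non-enolisable aldehyde 10 (aldol addition then loss of water, C2–C3 bond) to the iminium ion of enal 11; the ring A phenol, sitting ortho to O4, then adds to its beta carbon (O1–C2 bond) and hydrolysis of the resulting enamine frees 12 and the amine. The closest known reactions are amine-catalysed aldol condensations that give alpha-substituted cinnamaldehydes and iminium-catalysed oxa-Michael additions of phenols that close chromanes and flavanones, and a primary amine is used because alpha-branched enals are activated poorly by secondary amines. The dioxane ring closes 6-endo-trig, as in flavanone formation; a five-membered alternative would need attack at the non-electrophilic alpha carbon. C2 is set by the catalyst, whose protonated quinuclidine and trifluoroacetate-paired iminium ion should leave one face of the beta carbon open to the phenol (2R); C3 is set by protonation of the enamine and then equilibrates through that enamine to the trans (2R,3S) aldehyde, in which aryl and formyl are both pseudo-equatorial. The step needs cross- rather than self-condensation and kinetic control at C2: 10 cannot enolise and is used in excess while 8 rests as its lactol, so little free donor aldehyde is present, and the electron-poor pivaloyloxyaryl group disfavours ionisation at C2, leaving only the enamine-mediated reversal, which is limited by mild temperature and by stopping at full conversion.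

Step 7
Reactants: 12 methyl (E)-3-{(2R,3S)-3-formyl-2-[3-methoxy-4-(pivaloyloxy)phenyl]-2,3-dihydro-1,4-benzodioxin-6-yl}prop-2-enoate
Product: 13 methyl (E)-3-{(2R,3R)-3-(hydroxymethyl)-2-[3-methoxy-4-(pivaloyloxy)phenyl]-2,3-dihydro-1,4-benzodioxin-6-yl}prop-2-enoate
Conditions: NaBH4, THF/EtOH, −20 °C; aq. NH4Cl
Reagents that add atoms: none
Why: Borohydride reduction of an aldehyde, fast at low temperature relative to beta-elimination; it removes the carbonyl that makes C3–H acidic, so both centres are fixed (C3 changes from S to R only through the CIP priorities), and NaBH4 should leave the conjugated ester, the alkene and the aryl pivalate alone under these conditions.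

Step 8
Reactants: 13 methyl (E)-3-{(2R,3R)-3-(hydroxymethyl)-2-[3-methoxy-4-(pivaloyloxy)phenyl]-2,3-dihydro-1,4-benzodioxin-6-yl}prop-2-enoate
Product: 14 (E)-3-[(2R,3R)-2-(4-hydroxy-3-methoxyphenyl)-3-(hydroxymethyl)-2,3-dihydro-1,4-benzodioxin-6-yl]prop-2-enoic acid
Conditions: LiOH·H2O (6 equiv), THF/MeOH/H2O, rt, under argon; then 1 M HCl to pH 3 at 0 °C
Reagents that add atoms: lithium hydroxide, [Li+].[OH-]
Why: Saponification; hydroxide cleaves the methyl cinnamate and the aryl pivalate by acyl substitution, no stereocentre is alpha to a carbonyl any more, and room temperature, exclusion of air and cold acidification should keep the phenolic benzyl aryl ether intact.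

**Compound list**

1 | 3,4-dihydroxybenzaldehyde | O=Cc1ccc(O)c(O)c1 | starting material
2 | 3-hydroxy-4-(methoxymethoxy)benzaldehyde | O=Cc1ccc(OCOC)c(O)c1 | intermediate
3 | bromoacetaldehyde diethyl acetal (2-bromo-1,1-diethoxyethane) | CCOC(CBr)OCC | starting material
4 | 3-(2,2-diethoxyethoxy)-4-(methoxymethoxy)benzaldehyde | O=Cc1ccc(OCOC)c(OCC(OCC)OCC)c1 | intermediate
5 | methyl (triphenylphosphoranylidene)acetate | COC(=O)C=P(c1ccccc1)(c1ccccc1)c1ccccc1 | starting material
6 | methyl (E)-3-[3-(2,2-diethoxyethoxy)-4-(methoxymethoxy)phenyl]prop-2-enoate | COC(=O)/C=C/c1ccc(OCOC)c(OCC(OCC)OCC)c1 | intermediate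
7 | methyl (E)-3-[4-(methoxymethoxy)-3-(2-oxoethoxy)phenyl]prop-2-enoate (formed in the flask in step 4) | COC(=O)/C=C/c1ccc(OCOC)c(OCC=O)c1 | intermediate
8 | methyl (E)-3-[4-hydroxy-3-(2-oxoethoxy)phenyl]prop-2-enoate; ring-chain tautomer methyl (E)-3-(2-hydroxy-2,3-dihydro-1,4-benzodioxin-6-yl)prop-2-enoate, COC(=O)/C=C/c1ccc2OC(O)COc2c1 | COC(=O)/C=C/c1ccc(O)c(OCC=O)c1 | intermediate
9 | vanillin (4-hydroxy-3-methoxybenzaldehyde) | COc1cc(C=O)ccc1O | starting material
10 | 4-formyl-2-methoxyphenyl 2,2-dimethylpropanoate (vanillin pivalate) | COc1cc(C=O)ccc1OC(=O)C(C)(C)C | intermediate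
11 | methyl (E)-3-[4-hydroxy-3-({(1Z)-1-[3-methoxy-4-(pivaloyloxy)phenyl]-3-oxoprop-1-en-2-yl}oxy)phenyl]prop-2-enoate (present as its iminium ion in step 6) | O=C/C(Oc1cc(/C=C/C(=O)OC)ccc1O)=C/c1ccc(OC(=O)C(C)(C)C)c(OC)c1 | intermediate
12 | methyl (E)-3-{(2R,3S)-3-formyl-2-[3-methoxy-4-(pivaloyloxy)phenyl]-2,3-dihydro-1,4-benzodioxin-6-yl}prop-2-enoate (trans) | COc1cc([C@H]2Oc3ccc(/C=C/C(=O)OC)cc3O[C@@H]2C=O)ccc1OC(=O)C(C)(C)C | intermediate
13 | methyl (E)-3-{(2R,3R)-3-(hydroxymethyl)-2-[3-methoxy-4-(pivaloyloxy)phenyl]-2,3-dihydro-1,4-benzodioxin-6-yl}prop-2-enoate (trans) | COc1cc([C@H]2Oc3ccc(/C=C/C(=O)OC)cc3O[C@@H]2CO)ccc1OC(=O)C(C)(C)C | intermediate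
14 | (E)-3-[(2R,3R)-2-(4-hydroxy-3-methoxyphenyl)-3-(hydroxymethyl)-2,3-dihydro-1,4-benzodioxin-6-yl]prop-2-enoic acid (trans) | COc1cc([C@H]2Oc3ccc(/C=C/C(=O)O)cc3O[C@@H]2CO)ccc1O | target

**Step count**

Total: 8 steps. Longest linear sequence: 7 steps (steps 1 to 4 and 6 to 8 from 3,4-dihydroxybenzaldehyde); step 5 is a one-step side branch.

**Steps most likely to fail**

1. Step 6. The cross-condensation may be slow or lose out to self-aldol reaction of 8 or to resting of 8 as an N,O-aminal. The phenol may add with poor facial selectivity. The C2 centre may erode through enamine-mediated reversal of the oxa-Michael addition.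

   The fallback is an auxiliary-controlled route of known reactions that sets out from 2 (and from 9 for the aldehyde partner) and rejoins at 14. Wittig reaction of 2 with 5 (toluene, 80 °C) should give methyl (E)-3-[3-hydroxy-4-(methoxymethoxy)phenyl]prop-2-enoate F1. Its phenol is alkylated with (S)-4-benzyl-3-(bromoacetyl)oxazolidin-2-one (K2CO3, acetone, rt) to the aryloxyacetyl imide F2. Vanillin 9 is protected (MOMCl, i-Pr2NEt, CH2Cl2) as 3-methoxy-4-(methoxymethoxy)benzaldehyde F3. An Evans syn-aldol reaction of F2 (Bu2BOTf, i-Pr2NEt, CH2Cl2, −78 °C, then F3) should give the (2S,3R) aldol imide F4, the alpha carbon (the later C3) being set by the auxiliary through the Zimmerman–Traxler transition state. NaBH4 in THF/H2O removes the auxiliary reductively to give the (1R,2R)-1,3-diol F5. LiOH (THF/MeOH/H2O) saponifies the methyl ester to the diol acid F6 while both phenols are still masked. Finally 2 M aq. HCl in THF at 45 °C cleaves both MOM ethers, ionises the para-hydroxybenzylic alcohol, and lets the ring A phenol trap the cation. This closure is known for 1-aryl-2-(2-hydroxyaryloxy)propane-1,3-diols and should give the trans dioxane under thermodynamic control with C3 untouched, that is 14.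

2. Step 4. The acid strength needed to cleave the aryl MOM ether may degrade the aryloxyacetaldehyde once it is free (aldol oligomers, acetal-linked dimers of the lactol), or MOM cleavage may stall under conditions the aldehyde tolerates.

   The fallback separates the two unmaskings, sets out from 1 and rejoins at 8. Regioselective allylation of 1 (allyl bromide, K2CO3, acetone) should give 4-(allyloxy)-3-hydroxybenzaldehyde F7. Alkylation with 3 (K2CO3, KI, DMF, 100 °C) gives 4-(allyloxy)-3-(2,2-diethoxyethoxy)benzaldehyde F8. Wittig reaction with 5 gives methyl (E)-3-[4-(allyloxy)-3-(2,2-diethoxyethoxy)phenyl]prop-2-enoate F9. The phenol is freed under neutral conditions (Pd(PPh3)4, morpholine, THF, rt) to give methyl (E)-3-[3-(2,2-diethoxyethoxy)-4-hydroxyphenyl]prop-2-enoate F10. Only the acetal then remains, and it is hydrolysed with 1 M aq. HCl in THF at rt to 8.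

3. Step 8. During the slow saponification the liberated guaiacyl phenoxide may expel O1 through a para-quinone methide, which opens the dioxane ring and erodes the trans relationship at C2. The phenoxides may also oxidise in air.

   The fallback masks the guaiacyl oxygen with a base-stable group so that the ester is cleaved before the phenol is released. It sets out from 8 (with the aldehyde partner again made from 9) and rejoins at 14. The conditions of step 6 are applied to 8 and 3-methoxy-4-(methoxymethoxy)benzaldehyde F3. This should lead through the alpha-aryloxy enal F11 to the trans (2R,3S) aldehyde F12. NaBH4 reduction as in step 7 gives the (2R,3R) alcohol F13. LiOH (THF/MeOH/H2O, rt) gives the MOM-protected acid F14 with no phenoxide para to C2. Dilute acid (2 M aq. HCl, THF, 40 °C) then removes the MOM group to give 14; under acid any opening at C2 re-closes to the trans isomer and C3 is not affected.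

**Further compounds**

F1 | step 6 | methyl (E)-3-[3-hydroxy-4-(methoxymethoxy)phenyl]prop-2-enoate | COC(=O)/C=C/c1ccc(OCOC)c(O)c1
F2 | step 6 | methyl (E)-3-[3-{2-[(4S)-4-benzyl-2-oxooxazolidin-3-yl]-2-oxoethoxy}-4-(methoxymethoxy)phenyl]prop-2-enoate | COC(=O)/C=C/c1ccc(OCOC)c(OCC(=O)N2[C@@H](Cc3ccccc3)COC2=O)c1
F3 | step 6 | 3-methoxy-4-(methoxymethoxy)benzaldehyde | COCOc1ccc(C=O)cc1OC
F4 | step 6 | methyl (E)-3-[3-({(1R,2S)-3-[(4S)-4-benzyl-2-oxooxazolidin-3-yl]-1-hydroxy-1-[3-methoxy-4-(methoxymethoxy)phenyl]-3-oxopropan-2-yl}oxy)-4-(methoxymethoxy)phenyl]prop-2-enoate (syn aldol; 2S,3R in the acyl chain) | COC(=O)/C=C/c1ccc(OCOC)c(O[C@H](C(=O)N2[C@@H](Cc3ccccc3)COC2=O)[C@H](O)c2ccc(OCOC)c(OC)c2)c1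
F5 | step 6 | methyl (E)-3-[3-({(1R,2R)-1,3-dihydroxy-1-[3-methoxy-4-(methoxymethoxy)phenyl]propan-2-yl}oxy)-4-(methoxymethoxy)phenyl]prop-2-enoate | COC(=O)/C=C/c1ccc(OCOC)c(O[C@H](CO)[C@H](O)c2ccc(OCOC)c(OC)c2)c1
F6 | step 6 | (E)-3-[3-({(1R,2R)-1,3-dihydroxy-1-[3-methoxy-4-(methoxymethoxy)phenyl]propan-2-yl}oxy)-4-(methoxymethoxy)phenyl]prop-2-enoic acid | OC(=O)/C=C/c1ccc(OCOC)c(O[C@H](CO)[C@H](O)c2ccc(OCOC)c(OC)c2)c1
F7 | step 4 | 4-(allyloxy)-3-hydroxybenzaldehyde | O=Cc1ccc(OCC=C)c(O)c1
F8 | step 4 | 4-(allyloxy)-3-(2,2-diethoxyethoxy)benzaldehyde | O=Cc1ccc(OCC=C)c(OCC(OCC)OCC)c1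
F9 | step 4 | methyl (E)-3-[4-(allyloxy)-3-(2,2-diethoxyethoxy)phenyl]prop-2-enoate | COC(=O)/C=C/c1ccc(OCC=C)c(OCC(OCC)OCC)c1
F10 | step 4 | methyl (E)-3-[3-(2,2-diethoxyethoxy)-4-hydroxyphenyl]prop-2-enoate | COC(=O)/C=C/c1ccc(O)c(OCC(OCC)OCC)c1
F11 | step 8 | methyl (E)-3-[4-hydroxy-3-({(1Z)-1-[3-methoxy-4-(methoxymethoxy)phenyl]-3-oxoprop-1-en-2-yl}oxy)phenyl]prop-2-enoate | O=C/C(Oc1cc(/C=C/C(=O)OC)ccc1O)=C/c1ccc(OCOC)c(OC)c1
F12 | step 8 | methyl (E)-3-{(2R,3S)-3-formyl-2-[3-methoxy-4-(methoxymethoxy)phenyl]-2,3-dihydro-1,4-benzodioxin-6-yl}prop-2-enoate | COc1cc([C@H]2Oc3ccc(/C=C/C(=O)OC)cc3O[C@@H]2C=O)ccc1OCOC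
F13 | step 8 | methyl (E)-3-{(2R,3R)-3-(hydroxymethyl)-2-[3-methoxy-4-(methoxymethoxy)phenyl]-2,3-dihydro-1,4-benzodioxin-6-yl}prop-2-enoate | COc1cc([C@H]2Oc3ccc(/C=C/C(=O)OC)cc3O[C@@H]2CO)ccc1OCOC
F14 | step 8 | (E)-3-{(2R,3R)-3-(hydroxymethyl)-2-[3-methoxy-4-(methoxymethoxy)phenyl]-2,3-dihydro-1,4-benzodioxin-6-yl}prop-2-enoic acid | COc1cc([C@H]2Oc3ccc(/C=C/C(=O)O)cc3O[C@@H]2CO)ccc1OCOC
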